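The numbers in the tables were generated by integration from invented constants.

In a closed flask the reagent can be counted: what is free plus what has been consumed equals the charge. I started from that count because the zeta run, this very flask followed so far, levelled near half of the substrate charged from equal charges, and a count that lands there is two reagent consumed per product. That makes reagent the limiting reagent, and I carried one quantity: the reagent ceiling, the charged [reagent] divided by twice the charged [substrate], here 50.0%.

| flask | substrate | reagent | temperature | remark | time |
|---|---|---|---|---|---|
| zeta | 0.050 M | 0.050 M | 90 °C | the very flask that is asked about, followed so far |  |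
| alpha | 0.050 M | 0.10 M | 75 °C | run made earlier |  |
| flask | 0.050 M | 0.0500 M | 90 °C |  | 12 h |

| run | time / min | product / % |
|---|---|---|
| zeta | 150 | 38.0 |
| zeta | 300 | 46.4 |
| zeta | 480 | 49.3 |
| zeta | 600 | 49.6 |
| alpha | 8.00 | 0.4 |
| alpha | 25.0 | 1.3 |
| alpha | 40.0 | 3.4 |
| alpha | 60.0 | 6.7 |

(standard deviation of a reading: 0.3 percentage points)

- what is taken out of product is counted as made
- additions bring no volume worth counting

- product, in percent of the substrate first charged, at 12 h
- what to do for the largest gain in product; "none" if nothing gains more than 2 percentage points (dusk / summer / winter / midnight / none)
- product present, with what was taken out counted in, in percent of the substrate first charged, after dusk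
- product present, with what was taken out counted in, in percent of the substrate first charged, after midnight

- dusk: at 12 h take out 90% of the product then present, then wait 6.0 h
- summer: change nothing and wait 6.0 h more
- winter: at 12 h add reagent, 50.0% of the amount charged, then wait 6.0 h
- midnight: at 12 h raise the temperature by 25 K, then wait 6.0 h

I went through the settings in turn. For time, the gap between ceiling and readings fell from 3.6 percentage points at 300 min to 0.7 points at 480 min, which reads as a half-life of 76.2 min, so I put this flask at 49.9% at 12 h, and summer's 4.73 further half-lives could add 0.079 points. Dusk leaves the count unchanged, so I gave it the same small gain, though the readings do not exclude a reversible step. Midnight changes the pace, but the ceiling contains no temperature, so I gave it that gain too. Winter raises the ceiling itself, to 75.0%, and if the tail's pace held, nearly all of that rise would arrive, a gain far larger than the others, so I chose winter.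

The forecast, saying “I take reagent exhaustion as the working reading”, gave 49.8% against my 49.9%, chose winter, and put dusk and midnight at 50% and 50%.

The flask gave 49.6% at 12 h, and winter gained 22 points, reaching 71.5%, while dusk and midnight ended at 49.7% and 49.7%.

    substrate → intermediate A (k = 3.40 × 10⁻⁴ /s, Ea = 106 kJ/mol)
    reagent + intermediate B → product (k = 0.230 /M/s, Ea = 52.0 kJ/mol)
    intermediate A ⇌ intermediate C (K = 0.690, k = 1.60 × 10⁻⁴ /s, Ea = 113 kJ/mol, ΔH = −19.0 kJ/mol)
    reagent + intermediate A → intermediate B (k = 0.00480 /M/s, Ea = 62.0 kJ/mol)
    (constants at 90 °C)

At 12 h this flask held 0.156% of its reagent and 0% of its substrate, with intermediate A at 29.4% and intermediate C at 20.3%. Its product stood 0.40 points under the ceiling, and winter's stood 3.5 points under the raised one. In the neighbouring flask with 0.20 M of substrate the ceiling comes to 12.5%, and that flask stood at 12.0% with reagent at 0%.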